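**Retrosynthetic overview**

1. Target 32 ⇐ (dithiane hydrolysis, desilylation, acetylation, 1,3-anti reduction) ⇐ ten-membered C2 ketone 27. Its ring holds a Claisen retron, C2(=O)–C3–C4–C5=C6, with C2 on the quaternary C1 of the cyclohexene and C6 next to C7 of the γ-lactone.
2. Key disconnection C3–C4: 27 ⇐ transient eight-membered 2-methylene-oxocane 26 (ring O–C2–C1–C10–C9–C8–C7–C6, isopropenyl on C6) ⇐ seco ketal-alcohol 25 by intramolecular ketal exchange; the [3,3] shift expands 8 → 10 and delivers C2=O and the (5Z)-olefin.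
3. 25 ⇐ γ-lactone by intramolecular propanoate aldol on the C8 ketone (sets C8, C17) ⇐ C8–C9 union of dithiane 13 (C9 acyl anion, cyclohexene part) with aldehyde 19 (C4–C8, from (R)-glyceraldehyde acetonide).
4. 13 ⇐ quinone monoketal of methyl 5-methoxysalicylate: CBS reduction (C14), anti cuprate addition (C1), anti dithienium alkylation (C10), enol triflate/Stille (C20), Petasis methylenation (C3).
5. Ring order: cyclohexene (from the arene) → γ-lactone (step 21) → ten-membered carbocycle (step 23, last); the eight-membered ring is temporary.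

Key step: step 23

Remark: briarane numbering (C1–C20) is used for all intermediates; the C8 carbinol of 20 and the C6 carbinol (Felkin, 6,7-anti) are temporary stereocentres, erased in steps 18 and 23.

**Route**

Step 1
Reactants: 1 methyl 2-hydroxy-5-methoxybenzoate
Product: 2 methyl 3,3-dimethoxy-6-oxocyclohexa-1,4-diene-1-carboxylate
Conditions: PhI(OAc)2, MeOH, 0 °C
Reagents that add atoms: methanol (CO)
Why: Oxidative dearomatisation of a p-methoxyphenol with a hypervalent iodine reagent in methanol gives the quinone monoketal, which carries the future C14 carbonyl, the C2 ester on C1 and a masked C11 ketone.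

Step 2
Reactants: 2 methyl 3,3-dimethoxy-6-oxocyclohexa-1,4-diene-1-carboxylate
Product: 3 methyl 3,3-dimethoxy-6-oxocyclohex-1-ene-1-carboxylate
Conditions: H2 (1 atm), RhCl(PPh3)3 (5 mol%), toluene, rt
Reagents that add atoms: none
Why: Homogeneous hydrogenation with Wilkinson's catalyst should reduce only the unhindered disubstituted C12=C13 olefin and leave the trisubstituted, ester-bearing C1=C10 olefin next to the ketal.

Step 3
Reactants: 3 methyl 3,3-dimethoxy-6-oxocyclohex-1-ene-1-carboxylate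
Product: 4 methyl (6S)-6-hydroxy-3,3-dimethoxycyclohex-1-ene-1-carboxylate
Conditions: (R)-2-methyl-CBS-oxazaborolidine (10 mol%), catecholborane, toluene, −78 °C
Reagents that add atoms: none
Why: Corey–Bakshi–Shibata reduction of the α-substituted cyclohexenone, with the ester-bearing sp2 carbon as the large group, should give with the (R)-catalyst the (6S)-allylic alcohol, which is C14 of the target.

Step 4
Reactants: 4 methyl (6S)-6-hydroxy-3,3-dimethoxycyclohex-1-ene-1-carboxylate
Product: 5 methyl (6S)-6-hydroxy-3-oxocyclohex-1-ene-1-carboxylate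
Conditions: oxalic acid, wet SiO2, CH2Cl2, rt
Reagents that add atoms: water (O)
Why: Mild acid hydrolysis of the dimethyl ketal unmasks the C11 ketone as an enone conjugated through C10=C1 and leaves the allylic carbinol unchanged.

Step 5
Reactants: 5 methyl (6S)-6-hydroxy-3-oxocyclohex-1-ene-1-carboxylate
Product: 6 methyl (6S)-6-[(tert-butyldimethylsilyl)oxy]-3-oxocyclohex-1-ene-1-carboxylate
Conditions: TBSCl, imidazole, DMF, rt
Reagents that add atoms: tert-butyldimethylsilyl chloride (CC(C)(C)[Si](C)(C)Cl)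
Why: Silylation protects O14 and makes it the bulky γ-substituent that controls the face of the following conjugate addition.

Step 6
Reactants: 6 methyl (6S)-6-[(tert-butyldimethylsilyl)oxy]-3-oxocyclohex-1-ene-1-carboxylate
Product: 7 methyl (1R,6S)-6-[(tert-butyldimethylsilyl)oxy]-1-methyl-3-[(trimethylsilyl)oxy]cyclohex-2-ene-1-carboxylate
Conditions: Me2CuLi, TMSCl, THF, −78 °C
Reagents that add atoms: lithium dimethylcuprate ([Li+].C[Cu-]C); chlorotrimethylsilane (C[Si](C)(C)Cl)
Why: Conjugate addition of the Gilman cuprate to the γ-silyloxy enone at C1 (β to the ketone), anti to the neighbouring OTBS group, sets the quaternary centre with methyl trans to O14, and TMSCl traps the enolate regiospecifically as the C10=C11 silyl enol ether.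

Step 7
Reactants: 7 methyl (1R,6S)-6-[(tert-butyldimethylsilyl)oxy]-1-methyl-3-[(trimethylsilyl)oxy]cyclohex-2-ene-1-carboxylate
Product: 8 methyl (1R,2R,6S)-6-[(tert-butyldimethylsilyl)oxy]-2-(1,3-dithian-2-yl)-1-methyl-3-oxocyclohexane-1-carboxylate
Conditions: 1,3-dithian-2-ylium tetrafluoroborate (from 1,3-dithiane and Ph3CBF4), CH2Cl2, −78 °C
Reagents that add atoms: 1,3-dithian-2-ylium tetrafluoroborate (C1CS[CH+]SC1.F[B-](F)(F)F)
Why: Alkylation of the silyl enol ether by the dithienium cation (Mukaiyama-type reaction with a formyl cation equivalent) should occur axially on the face opposite the pseudoaxial ester on C1 and so place C9 trans to C2.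

Step 8
Reactants: 8 methyl (1R,2R,6S)-6-[(tert-butyldimethylsilyl)oxy]-2-(1,3-dithian-2-yl)-1-methyl-3-oxocyclohexane-1-carboxylate
Product: 9 methyl (1R,2R,6S)-6-[(tert-butyldimethylsilyl)oxy]-2-(1,3-dithian-2-yl)-1-methyl-3-{[(trifluoromethyl)sulfonyl]oxy}cyclohex-3-ene-1-carboxylate
Conditions: KHMDS, THF, −78 °C; then PhNTf2
Reagents that add atoms: N-phenylbis(trifluoromethanesulfonimide) (O=S(=O)(N(c1ccccc1)S(=O)(=O)C(F)(F)F)C(F)(F)F)
Why: Kinetic deprotonation occurs at the unhindered C12 methylene, and O-triflation of the enolate gives the C11=C12 enol triflate without epimerising C10.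

Step 9
Reactants: 9 methyl (1R,2R,6S)-6-[(tert-butyldimethylsilyl)oxy]-2-(1,3-dithian-2-yl)-1-methyl-3-{[(trifluoromethyl)sulfonyl]oxy}cyclohex-3-ene-1-carboxylate
Product: 10 methyl (1R,2S,6S)-6-[(tert-butyldimethylsilyl)oxy]-2-(1,3-dithian-2-yl)-3-(hydroxymethyl)-1-methylcyclohex-3-ene-1-carboxylate
Conditions: Pd(PPh3)4 (5 mol%), Bu3SnCH2OH, LiCl, dioxane, 90 °C
Reagents that add atoms: (tributylstannyl)methanol (CCCC[Sn](CCCC)(CCCC)CO)
Why: Stille coupling of the enol triflate with the hydroxymethylstannane attaches C20 at the oxidation level of the target and fixes the C11=C12 olefin.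

Step 10
Reactants: 10 methyl (1R,2S,6S)-6-[(tert-butyldimethylsilyl)oxy]-2-(1,3-dithian-2-yl)-3-(hydroxymethyl)-1-methylcyclohex-3-ene-1-carboxylate
Product: 11 C20 TBDPS ether of 10
Conditions: TBDPSCl, imidazole, DMF, 0 °C
Reagents that add atoms: tert-butyldiphenylsilyl chloride (CC(C)(C)[Si](Cl)(c1ccccc1)c1ccccc1)
Why: Silylation of the primary allylic alcohol with the robust TBDPS group, which must outlast the secondary TBS and tertiary TES ethers in the endgame.

Step 11
Reactants: 11 C20 TBDPS ether of 10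
Product: 13 C2 dimethyl ketal (cyclohexene fragment), via methyl enol ether 12 (not isolated)
Conditions: Cp2TiMe2, toluene, 70 °C; then MeOH, PPTS (cat.), 0 °C
Reagents that add atoms: dimethyltitanocene (C[Ti](C)(C1C=CC=C1)C1C=CC=C1); methanol (CO)
Why: Petasis methylenation of the only carbonyl group converts the ester into the methyl enol ether (C3 added), and acid-catalysed addition of methanol stores it as the base-stable dimethyl ketal of the C2 methyl ketone.

Step 12
Reactants: 14 (R)-2,2-dimethyl-1,3-dioxolane-4-carbaldehyde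
Product: 15 (S)-1-[(R)-2,2-dimethyl-1,3-dioxolan-4-yl]-2-methylprop-2-en-1-ol
Conditions: isopropenylmagnesium bromide, THF, −78 °C
Reagents that add atoms: isopropenylmagnesium bromide (CC(=C)[Mg]Br)
Why: Grignard addition under Felkin–Anh (non-chelation) control is expected to favour the 6,7-anti alcohol, which is separated from the minor syn isomer.

Step 13
Reactants: 15 (S)-1-[(R)-2,2-dimethyl-1,3-dioxolan-4-yl]-2-methylprop-2-en-1-ol
Product: 16 (R)-4-{(S)-1-[(4-methoxybenzyl)oxy]-2-methylprop-2-en-1-yl}-2,2-dimethyl-1,3-dioxolane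
Conditions: NaH, PMBCl, Bu4NI (cat.), DMF, 0 °C to rt
Reagents that add atoms: 4-methoxybenzyl chloride (COc1ccc(CCl)cc1)
Why: Williamson etherification protects O6 as the PMB ether, which is removed oxidatively just before the key step.

Step 14
Reactants: 16 (R)-4-{(S)-1-[(4-methoxybenzyl)oxy]-2-methylprop-2-en-1-yl}-2,2-dimethyl-1,3-dioxolane
Product: 17 (2R,3S)-3-[(4-methoxybenzyl)oxy]-4-methylpent-4-ene-1,2-diol
Conditions: AcOH/H2O (4:1), 40 °C
Reagents that add atoms: none
Why: Acid hydrolysis of the acetonide frees the 7,8-diol without affecting the PMB ether.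

Step 15
Reactants: 17 (2R,3S)-3-[(4-methoxybenzyl)oxy]-4-methylpent-4-ene-1,2-diol
Product: 18 (2R,3S)-3-[(4-methoxybenzyl)oxy]-4-methyl-1,2-bis[(triethylsilyl)oxy]pent-4-ene
Conditions: TESCl, imidazole, CH2Cl2, 0 °C
Reagents that add atoms: chlorotriethylsilane (CC[Si](Cl)(CC)CC)
Why: Silylation of both hydroxyls sets up the selective oxidation of the primary position.

Step 16
Reactants: 18 (2R,3S)-3-[(4-methoxybenzyl)oxy]-4-methyl-1,2-bis[(triethylsilyl)oxy]pent-4-ene
Product: 19 (2S,3S)-3-[(4-methoxybenzyl)oxy]-4-methyl-2-[(triethylsilyl)oxy]pent-4-enal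
Conditions: (COCl)2, DMSO, CH2Cl2, −78 to −30 °C; then Et3N
Reagents that add atoms: none
Why: Under Swern conditions the primary TES ether is cleaved and oxidised directly to the aldehyde while the secondary TES ether survives (selective Swern oxidation of primary silyl ethers), and the α-stereocentre is retained at low temperature.

Step 17
Reactants: 13 C2 dimethyl ketal (cyclohexene fragment); 19 (2S,3S)-3-[(4-methoxybenzyl)oxy]-4-methyl-2-[(triethylsilyl)oxy]pent-4-enal
Product: 20 C8–C9 coupling product (C8 carbinol, both epimers)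
Conditions: 13, t-BuLi, THF/HMPA (10:1), −78 °C; then 19, −78 °C
Reagents that add atoms: none
Why: Corey–Seebach reaction in which the lithiated 2-alkyl-1,3-dithiane (acyl anion equivalent of C9) adds to the aldehyde to form the C8–C9 bond; the C8 configuration is irrelevant because it is oxidised next.

Step 18
Reactants: 20 C8–C9 coupling product (C8 carbinol, both epimers)
Product: 21 C8 ketone
Conditions: Dess–Martin periodinane, NaHCO3, CH2Cl2, 0 °C
Reagents that add atoms: none
Why: Buffered Dess–Martin oxidation gives the C8 ketone flanked by the dithiane, the electrophile of the lactone-forming aldol.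

Step 19
Reactants: 21 C8 ketone
Product: 22 C7 α-hydroxy ketone
Conditions: PPTS, MeOH, 0 °C
Reagents that add atoms: none
Why: Acid methanolysis cleaves the secondary TES ether selectively over the TBS, TBDPS and PMB ethers, and the dimethyl ketal only exchanges degenerately with methanol.

Step 20
Reactants: 22 C7 α-hydroxy ketone
Product: 23 C7 propanoate
Conditions: (EtCO)2O, Et3N, DMAP (cat.), CH2Cl2, 0 °C
Reagents that add atoms: propanoic anhydride (CCC(=O)OC(=O)CC)
Why: DMAP-catalysed acylation puts on O7 the propanoate that carries C17–C19 of the lactone.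

Step 21
Reactants: 23 C7 propanoate
Product: 24 γ-lactone with C8-OTES and C6-OPMB
Conditions: LiHMDS, THF, −78 °C; then TESOTf, −78 to −40 °C
Reagents that add atoms: triethylsilyl trifluoromethanesulfonate (CC[Si](CC)(CC)OS(=O)(=O)C(F)(F)F)
Why: Intramolecular aldol addition of the propanoate lithium enolate to the C8 ketone (aldol lactonisation, 5-exo) closes the γ-lactone; the bulky dithiane-bearing carbon should end up trans to the C6 substituent (O8 cis to C6) and the C17 methyl trans to C9, and the tertiary alkoxide is silylated in situ.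

Step 22
Reactants: 24 γ-lactone with C8-OTES and C6-OPMB
Product: 25 γ-lactone C6 allylic alcohol (seco precursor)
Conditions: DDQ, CH2Cl2/pH 7 buffer, 0 °C
Reagents that add atoms: none
Why: Oxidative cleavage of the PMB ether with buffered DDQ frees O6, the only free hydroxyl of the key-step precursor.

Step 23
Reactants: 25 γ-lactone C6 allylic alcohol (seco precursor)
Product: 27 ten-membered C2 ketone with (5Z)-olefin, via cyclic enol ether 26 (not isolated)
Conditions: PPTS (10 mol%), mesitylene (0.002 M), 4 Å MS (Soxhlet), 150 °C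
Reagents that add atoms: none
Why: Proposed new method: under acid catalysis the C2 dimethyl ketal ionises to the oxocarbenium ion, the only free hydroxyl (C6–OH) adds, and loss of the second methanol gives the eight-membered 2-methylene-oxocane 26 (O–C2–C1–C10–C9–C8–C7–C6), an allyl vinyl ether that undergoes [3,3]-sigmatropic rearrangement to form C3–C4, the C2 ketone and the C5=C6 olefin. The closest known reactions are the acid-catalysed ketal Claisen rearrangement of allylic alcohols with ketone dimethyl ketals or 2-methoxypropene (intermolecular) and the Claisen ring expansion of 2-methylene-6-vinyl-tetrahydropyrans to cyclooctenones; new here is that the mixed ketal forms intramolecularly through a medium ring. The ten-membered carbocycle is closed by this two-carbon ring expansion of the transient oxocane (8-exo ketal exchange, then a chair-like [3,3] transition state bridged by the five-atom chain C1–C10–C9–C8–C7), and the irreversible rearrangement drains the unfavourable ketal-exchange equilibria. No stereocentre is created (C6 is destroyed, C2 becomes sp2); the only stereochemical element, the 5Z olefin, is controlled by the bridge, which forces C7 into the axial position of the transition state, the reverse of the E-preference of untethered Claisen reactions. The step needs intramolecular exchange to beat oligomerisation and competing ring sizes: high dilution and continuous removal of methanol serve the first, and the second is secured by the substrate, in which C6–OH is the only free hydroxyl (O8 is silylated so that the six-membered C2/O8 ketal cannot form, O14 and O20 are capped). C9 is kept as the dithiane so that C10–H stays non-enolisable under the hot acidic conditions.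

Step 24
Reactants: 27 ten-membered C2 ketone with (5Z)-olefin
Product: 28 C14,C8-diol C2 ketone
Conditions: HF·pyridine, pyridine, THF, 0 °C to rt
Reagents that add atoms: none
Why: Buffered HF·pyridine should cleave the secondary TBS and tertiary TES ethers faster than the primary TBDPS ether, exposing the C14 hydroxyl as the directing group for the next step.

Step 25
Reactants: 28 C14,C8-diol C2 ketone
Product: 29 (2S)-C2,C14 anti-diol
Conditions: Me4NBH(OAc)3, AcOH/MeCN, −20 °C
Reagents that add atoms: none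
Why: Evans–Saksena reduction, in which the alkoxy(acetoxy)borohydride formed at O14 delivers hydride intramolecularly to the β-ketone; this should give the 1,3-anti diol and thus the (2S) carbinol.

Step 26
Reactants: 29 (2S)-C2,C14 anti-diol
Product: 30 C2,C14 diacetate
Conditions: Ac2O, pyridine, DMAP (cat.), CH2Cl2, rt
Reagents that add atoms: acetic anhydride (CC(=O)OC(C)=O)
Why: DMAP-catalysed acetylation esterifies the two secondary alcohols at C2 and C14, while the hindered tertiary C8 hydroxyl is expected to stay free.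

Step 27
Reactants: 30 C2,C14 diacetate
Product: 31 C20 alcohol (C9 dithiane of the target)
Conditions: HF·pyridine, THF, rt
Reagents that add atoms: none
Why: Fluoride cleavage of the remaining silyl ether liberates the C20 allylic alcohol without touching the acetates.

Step 28
Reactants: 31 C20 alcohol (C9 dithiane of the target)
Product: 32 target CNP0140109.1
Conditions: MeI, CaCO3, MeCN/H2O (9:1), 45 °C
Reagents that add atoms: water (O)
Why: Alkylative hydrolysis of the dithiane (S-methylation, then hydrolysis at neutral pH) unveils the C9 ketone last, so that the sensitive β,γ-unsaturated α-hydroxy ketone never meets harsh conditions.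

**Compound list**

1 | methyl 2-hydroxy-5-methoxybenzoate | COC(=O)c1cc(OC)ccc1O | starting material
2 | methyl 3,3-dimethoxy-6-oxocyclohexa-1,4-diene-1-carboxylate | COC(=O)C1=CC(OC)(OC)C=CC1=O | intermediate
3 | methyl 3,3-dimethoxy-6-oxocyclohex-1-ene-1-carboxylate | COC(=O)C1=CC(OC)(OC)CCC1=O | intermediate
4 | methyl (6S)-6-hydroxy-3,3-dimethoxycyclohex-1-ene-1-carboxylate | O[C@H]1CCC(OC)(OC)C=C1C(=O)OC | intermediate
5 | methyl (6S)-6-hydroxy-3-oxocyclohex-1-ene-1-carboxylate | O[C@H]1CCC(=O)C=C1C(=O)OC | intermediate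
6 | methyl (6S)-6-[(tert-butyldimethylsilyl)oxy]-3-oxocyclohex-1-ene-1-carboxylate | CC(C)(C)[Si](C)(C)O[C@H]1CCC(=O)C=C1C(=O)OC | intermediate
7 | methyl (1R,6S)-6-[(tert-butyldimethylsilyl)oxy]-1-methyl-3-[(trimethylsilyl)oxy]cyclohex-2-ene-1-carboxylate (methyl trans to OTBS) | CC(C)(C)[Si](C)(C)O[C@H]1CCC(O[Si](C)(C)C)=C[C@@]1(C)C(=O)OC | intermediate
8 | methyl (1R,2R,6S)-6-[(tert-butyldimethylsilyl)oxy]-2-(1,3-dithian-2-yl)-1-methyl-3-oxocyclohexane-1-carboxylate (dithianyl trans to ester) | CC(C)(C)[Si](C)(C)O[C@H]1CCC(=O)[C@H](C2SCCCS2)[C@@]1(C)C(=O)OC | intermediate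
9 | methyl (1R,2R,6S)-6-[(tert-butyldimethylsilyl)oxy]-2-(1,3-dithian-2-yl)-1-methyl-3-{[(trifluoromethyl)sulfonyl]oxy}cyclohex-3-ene-1-carboxylate | CC(C)(C)[Si](C)(C)O[C@H]1CC=C(OS(=O)(=O)C(F)(F)F)[C@H](C2SCCCS2)[C@@]1(C)C(=O)OC | intermediate
10 | methyl (1R,2S,6S)-6-[(tert-butyldimethylsilyl)oxy]-2-(1,3-dithian-2-yl)-3-(hydroxymethyl)-1-methylcyclohex-3-ene-1-carboxylate | CC(C)(C)[Si](C)(C)O[C@H]1CC=C(CO)[C@H](C2SCCCS2)[C@@]1(C)C(=O)OC | intermediate
11 | C20 TBDPS ether of 10 | CC(C)(C)[Si](C)(C)O[C@H]1CC=C(CO[Si](c2ccccc2)(c2ccccc2)C(C)(C)C)[C@H](C2SCCCS2)[C@@]1(C)C(=O)OC | intermediate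
12 | methyl enol ether (1-methoxyvinyl group on C1; C2=C3) | CC(C)(C)[Si](C)(C)O[C@H]1CC=C(CO[Si](c2ccccc2)(c2ccccc2)C(C)(C)C)[C@H](C2SCCCS2)[C@@]1(C)C(=C)OC | intermediate
13 | C2 dimethyl ketal (cyclohexene fragment: C14-OTBS, C20-OTBDPS, C9 dithiane) | CC(C)(C)[Si](C)(C)O[C@H]1CC=C(CO[Si](c2ccccc2)(c2ccccc2)C(C)(C)C)[C@H](C2SCCCS2)[C@@]1(C)C(C)(OC)OC | intermediate
14 | (R)-2,2-dimethyl-1,3-dioxolane-4-carbaldehyde | O=C[C@H]1COC(C)(C)O1 | starting material
15 | (S)-1-[(R)-2,2-dimethyl-1,3-dioxolan-4-yl]-2-methylprop-2-en-1-ol | C=C(C)[C@H](O)[C@H]1COC(C)(C)O1 | intermediate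
16 | (R)-4-{(S)-1-[(4-methoxybenzyl)oxy]-2-methylprop-2-en-1-yl}-2,2-dimethyl-1,3-dioxolane | C=C(C)[C@H](OCc1ccc(OC)cc1)[C@H]2COC(C)(C)O2 | intermediate
17 | (2R,3S)-3-[(4-methoxybenzyl)oxy]-4-methylpent-4-ene-1,2-diol | C=C(C)[C@H](OCc1ccc(OC)cc1)[C@H](O)CO | intermediate
18 | (2R,3S)-3-[(4-methoxybenzyl)oxy]-4-methyl-1,2-bis[(triethylsilyl)oxy]pent-4-ene | C=C(C)[C@H](OCc1ccc(OC)cc1)[C@H](O[Si](CC)(CC)CC)CO[Si](CC)(CC)CC | intermediate
19 | (2S,3S)-3-[(4-methoxybenzyl)oxy]-4-methyl-2-[(triethylsilyl)oxy]pent-4-enal | C=C(C)[C@H](OCc1ccc(OC)cc1)[C@H](O[Si](CC)(CC)CC)C=O | intermediate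
20 | C8–C9 coupling product (C8 carbinol, both epimers; C7-OTES, C6-OPMB) | CC(C)(C)[Si](C)(C)O[C@H]1CC=C(CO[Si](c2ccccc2)(c2ccccc2)C(C)(C)C)[C@H](C2(SCCCS2)C(O)[C@@H](O[Si](CC)(CC)CC)[C@@H](OCc2ccc(OC)cc2)C(C)=C)[C@@]1(C)C(C)(OC)OC | intermediate
21 | C8 ketone | CC(C)(C)[Si](C)(C)O[C@H]1CC=C(CO[Si](c2ccccc2)(c2ccccc2)C(C)(C)C)[C@H](C2(SCCCS2)C(=O)[C@@H](O[Si](CC)(CC)CC)[C@@H](OCc2ccc(OC)cc2)C(C)=C)[C@@]1(C)C(C)(OC)OC | intermediate
22 | C7 α-hydroxy ketone | CC(C)(C)[Si](C)(C)O[C@H]1CC=C(CO[Si](c2ccccc2)(c2ccccc2)C(C)(C)C)[C@H](C2(SCCCS2)C(=O)[C@@H](O)[C@@H](OCc2ccc(OC)cc2)C(C)=C)[C@@]1(C)C(C)(OC)OC | intermediate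
23 | C7 propanoate | CC(C)(C)[Si](C)(C)O[C@H]1CC=C(CO[Si](c2ccccc2)(c2ccccc2)C(C)(C)C)[C@H](C2(SCCCS2)C(=O)[C@@H](OC(=O)CC)[C@@H](OCc2ccc(OC)cc2)C(C)=C)[C@@]1(C)C(C)(OC)OC | intermediate
24 | γ-lactone (O7–C19) with C8-OTES, 17-methyl cis to O8, C6-OPMB | CC(C)(C)[Si](C)(C)O[C@H]1CC=C(CO[Si](c2ccccc2)(c2ccccc2)C(C)(C)C)[C@H](C2(SCCCS2)[C@@]3(O[Si](CC)(CC)CC)[C@H]([C@@H](OCc2ccc(OC)cc2)C(C)=C)OC(=O)[C@@H]3C)[C@@]1(C)C(C)(OC)OC | intermediate
25 | γ-lactone C6 allylic alcohol (seco precursor) | CC(C)(C)[Si](C)(C)O[C@H]1CC=C(CO[Si](c2ccccc2)(c2ccccc2)C(C)(C)C)[C@H](C2(SCCCS2)[C@@]3(O[Si](CC)(CC)CC)[C@H]([C@@H](O)C(C)=C)OC(=O)[C@@H]3C)[C@@]1(C)C(C)(OC)OC | intermediate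
26 | eight-membered cyclic enol ether (2-methylene-oxocane O6–C2, isopropenyl on C6) | CC(C)(C)[Si](C)(C)O[C@H]1CC=C(CO[Si](c2ccccc2)(c2ccccc2)C(C)(C)C)[C@@H]2C3(SCCCS3)[C@@]4(O[Si](CC)(CC)CC)[C@H]([C@@H](OC(=C)[C@@]12C)C(C)=C)OC(=O)[C@@H]4C | intermediate
27 | ten-membered C2 ketone with (5Z)-olefin (C9 dithiane, C8-OTES, C14-OTBS, C20-OTBDPS) | CC(C)(C)[Si](C)(C)O[C@H]1CC=C(CO[Si](c2ccccc2)(c2ccccc2)C(C)(C)C)[C@@H]2C3(SCCCS3)[C@@]4(O[Si](CC)(CC)CC)[C@H](/C=C(/C)CCC(=O)[C@]21C)OC(=O)[C@@H]4C | intermediate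
28 | C14,C8-diol C2 ketone (C20-OTBDPS) | O[C@H]1CC=C(CO[Si](c2ccccc2)(c2ccccc2)C(C)(C)C)[C@@H]2C3(SCCCS3)[C@@]4(O)[C@H](/C=C(/C)CCC(=O)[C@]21C)OC(=O)[C@@H]4C | intermediate
29 | (2S)-C2,C14 anti-diol | O[C@H]1CC=C(CO[Si](c2ccccc2)(c2ccccc2)C(C)(C)C)[C@@H]2C3(SCCCS3)[C@@]4(O)[C@H](/C=C(/C)CC[C@H](O)[C@]21C)OC(=O)[C@@H]4C | intermediate
30 | C2,C14 diacetate | CC(=O)O[C@H]1CC=C(CO[Si](c2ccccc2)(c2ccccc2)C(C)(C)C)[C@@H]2C3(SCCCS3)[C@@]4(O)[C@H](/C=C(/C)CC[C@H](OC(C)=O)[C@]21C)OC(=O)[C@@H]4C | intermediate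
31 | C20 alcohol (C9 dithiane of the target) | CC(=O)O[C@H]1CC=C(CO)[C@@H]2C3(SCCCS3)[C@@]4(O)[C@H](/C=C(/C)CC[C@H](OC(C)=O)[C@]21C)OC(=O)[C@@H]4C | intermediate
32 | target CNP0140109.1 (briarane: 2,14-diacetate, 8,20-diol, 9-ketone, 5Z,11-diene, γ-lactone to O7) | CC(=O)O[C@H]1CC=C(CO)[C@@H]2C(=O)[C@@]3(O)[C@H](/C=C(/C)CC[C@H](OC(C)=O)[C@]21C)OC(=O)[C@@H]3C | target

**Step count**

Total step count: 28. Longest linear sequence: 23 steps (steps 1–11 and 17–28).

**Steps most likely to fail**

Step 23 (proposed new method). The intramolecular ketal exchange to the strained eight-membered mixed ketal may not compete with oligomeric exchange, or with simple loss of methanol to the open-chain enol ether, so that no allyl vinyl ether forms and nothing rearranges. The fallback uses known chemistry and sets out from 25. The C6 alcohol is converted with methyl chloroformate and pyridine into the allylic methyl carbonate F1. The ketal is hydrolysed with PPTS in wet acetone to the methyl ketone F2. Soft enolisation with TMSOTf and Et3N at −78 °C gives the TMS enol ether F3, where only C3 can be enolised. Pd2(dba)3/dppe in THF at 60 °C under high dilution then effects a Tsuji–Trost allylation of the silyl enol ether by the π-allylpalladium complex at its unsubstituted terminus C4. The ring constraint and the 2-methyl group of the allyl unit should favour the anti complex and hence the Z olefin. The fallback comes back to the route at 27.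

Step 21. Deprotonation may take place at C7 of the α-acyloxy ketone instead of at the propanoate, leading to epimerisation at C7 or acyl migration and no ring closure. The fallback sets out from 22, which is acylated with 2-bromopropanoyl bromide and pyridine to the 2-bromopropanoate F4. SmI2 in THF at −78 °C generates the samarium enolate reductively, and an intramolecular Reformatsky addition to the C8 ketone gives the hydroxy lactone F5. Silylation with TESOTf and 2,6-lutidine brings it back to the route at 24.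

Step 25. Facial selectivity of the intramolecular hydride delivery may be poor or reversed, because the chair-like transition state is distorted by the quaternary C1 and the medium ring. The fallback sets out from 27 and uses reagent control: (R)-Me-CBS and catecholborane reduce the fully silylated ketone, with the quaternary C1 side as the large group, to the (2S)-alcohol F6. HF·pyridine under the conditions of step 24 then removes the TBS and TES ethers and brings the material back to the route at 29.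

**Further compounds**

F1 | step 23 | C6 allylic methyl carbonate of 25 | CC(C)(C)[Si](C)(C)O[C@H]1CC=C(CO[Si](c2ccccc2)(c2ccccc2)C(C)(C)C)[C@H](C2(SCCCS2)[C@@]3(O[Si](CC)(CC)CC)[C@H]([C@@H](OC(=O)OC)C(C)=C)OC(=O)[C@@H]3C)[C@@]1(C)C(C)(OC)OC
F2 | step 23 | C2 methyl ketone carbonate | CC(C)(C)[Si](C)(C)O[C@H]1CC=C(CO[Si](c2ccccc2)(c2ccccc2)C(C)(C)C)[C@H](C2(SCCCS2)[C@@]3(O[Si](CC)(CC)CC)[C@H]([C@@H](OC(=O)OC)C(C)=C)OC(=O)[C@@H]3C)[C@@]1(C)C(C)=O
F3 | step 23 | C2=C3 trimethylsilyl enol ether carbonate | CC(C)(C)[Si](C)(C)O[C@H]1CC=C(CO[Si](c2ccccc2)(c2ccccc2)C(C)(C)C)[C@H](C2(SCCCS2)[C@@]3(O[Si](CC)(CC)CC)[C@H]([C@@H](OC(=O)OC)C(C)=C)OC(=O)[C@@H]3C)[C@@]1(C)C(=C)O[Si](C)(C)C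
F4 | step 21 | C7 2-bromopropanoate of 22 | CC(C)(C)[Si](C)(C)O[C@H]1CC=C(CO[Si](c2ccccc2)(c2ccccc2)C(C)(C)C)[C@H](C2(SCCCS2)C(=O)[C@@H](OC(=O)C(C)Br)[C@@H](OCc2ccc(OC)cc2)C(C)=C)[C@@]1(C)C(C)(OC)OC
F5 | step 21 | γ-lactone with free C8 hydroxyl | CC(C)(C)[Si](C)(C)O[C@H]1CC=C(CO[Si](c2ccccc2)(c2ccccc2)C(C)(C)C)[C@H](C2(SCCCS2)[C@@]3(O)[C@H]([C@@H](OCc2ccc(OC)cc2)C(C)=C)OC(=O)[C@@H]3C)[C@@]1(C)C(C)(OC)OC
F6 | step 25 | (2S)-C2 alcohol with C14-OTBS, C8-OTES and C20-OTBDPS | CC(C)(C)[Si](C)(C)O[C@H]1CC=C(CO[Si](c2ccccc2)(c2ccccc2)C(C)(C)C)[C@@H]2C3(SCCCS3)[C@@]4(O[Si](CC)(CC)CC)[C@H](/C=C(/C)CC[C@H](O)[C@]21C)OC(=O)[C@@H]4C
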